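**Retrosynthetic overview**
- Isoflavone ⇒ phloroglucinol + a tert-butyl α-formyl(aryl)acetate: C4–C4a and O1–C2 (ring C) come from a thermal aryl(formyl)ketene annulation on unprotected phloroglucinol.
- In the same pot the B-ring ethers rearrange: the 4'-O-(1,1-dimethylpropargyl) ether closes the 2H-pyran (ring D) at C5', and the 3'-O-(1,1-dimethylallyl) ether delivers the 2'-prenyl group and frees the 3'-OH.
- α-Formyl ester ⇒ aryl aldehyde + tert-butyl diazoacetate by aryl-shift homologation (CHO carbon becomes C2, diazo carbon C3, ester carbon C4).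
- Aryl aldehyde ⇒ 3,4-dihydroxybenzaldehyde by two regiocontrolled O-alkylations (4-OH first, since it is para to CHO).
- Ring order: A and B are bought; C, then D, are both formed in the last operation.

Assumption: the target has no stereocentre and no stereogenic double bond, so the achiral constitution given is the single compound to be made; all five starting materials are taken as catalogue chemicals.

**Step 1**
Reactants: 1 3,4-dihydroxybenzaldehyde; 2 3-chloro-3-methylbut-1-yne
Product: 3 3-hydroxy-4-[(2-methylbut-3-yn-2-yl)oxy]benzaldehyde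
Conditions: 2 (1.5 equiv), K2CO3 (1.1 equiv), KI (0.1 equiv), CuI (5 mol %), DMF, 55 °C
Reagents that add atoms: none
Why: Copper-assisted Williamson-type propargylic etherification; the 4-OH (para to the formyl group) is about three pK units more acidic than the 3-OH, so one equivalent of weak base alkylates it selectively, and 55 °C is below the onset of the propargyl Claisen rearrangement.

**Step 2**
Reactants: 3 3-hydroxy-4-[(2-methylbut-3-yn-2-yl)oxy]benzaldehyde; 4 tert-butyl 2-methylbut-3-en-2-yl carbonate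
Product: 5 3-[(2-methylbut-3-en-2-yl)oxy]-4-[(2-methylbut-3-yn-2-yl)oxy]benzaldehyde
Conditions: 4 (1.5 equiv), Pd(PPh3)4 (2 mol %), THF, 0 °C → rt
Reagents that add atoms: none
Why: Tsuji–Trost decarboxylative O-allylation in which the phenoxide attacks the more substituted terminus of the π-(1,1-dimethylallyl)palladium complex under kinetic control to give the tertiary (reverse-prenyl) aryl ether; the terminal alkyne and aldehyde are inert to Pd(0) without copper or added base.

**Step 3**
Reactants: 5 3-[(2-methylbut-3-en-2-yl)oxy]-4-[(2-methylbut-3-yn-2-yl)oxy]benzaldehyde; 6 tert-butyl diazoacetate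
Product: 7 tert-butyl (2Z)-3-hydroxy-2-{3-[(2-methylbut-3-en-2-yl)oxy]-4-[(2-methylbut-3-yn-2-yl)oxy]phenyl}prop-2-enoate
Conditions: 6 (1.3 equiv, slow addition), HBF4·OEt2 (10 mol %), CH2Cl2, −78 °C
Reagents that add atoms: none
Why: Acid-catalysed addition of the diazoester to the aldehyde followed by 1,2-aryl shift with loss of N2 (the aryl-migration variant of the Roskamp homologation), which is favoured over hydride shift for electron-rich 3,4-dialkoxyaryl groups; the product is isolated as the hydrogen-bonded Z-enol, and catalytic acid at −78 °C is chosen to spare the two tertiary ethers.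

**Step 4**
Reactants: 7 tert-butyl (2Z)-3-hydroxy-2-{3-[(2-methylbut-3-en-2-yl)oxy]-4-[(2-methylbut-3-yn-2-yl)oxy]phenyl}prop-2-enoate; 8 phloroglucinol (benzene-1,3,5-triol)
Product: 14 5,7-dihydroxy-3-[8-hydroxy-2,2-dimethyl-7-(3-methylbut-2-en-1-yl)-2H-chromen-6-yl]-4H-chromen-4-one, via prenylphenol ester 9 (not isolated), via formylketene 10 (not isolated), via acylphloroglucinol enol 11 (not isolated), via isoflavone propargyl ether 12 (not isolated), via allenylcatechol isoflavone 13 (not isolated)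
Conditions: 8 (3 equiv), 4 Å MS, diglyme, Ar, 120 °C (1 h) → 155 °C (6 h)
Reagents that add atoms: none
Why: Proposed new method: the 1,1-dimethylallyl ether undergoes aromatic Claisen rearrangement to its only free ortho carbon C2' (9: 2'-prenyl, free 3'-OH); the tert-butyl β-oxo ester then loses tert-butanol by the retro-ene path known for tert-butyl β-keto esters to give aryl(formyl)ketene 10, which C-acylates the enolic C=C of phloroglucinol as in the Mentzer thermal chromone synthesis from phloroglucinol and β-keto esters (formal [4+2]/ene addition of an α-oxoketene) to give 11, and cyclodehydration closes ring C (12); the propargyl ether then rearranges (Claisen) to its only free ortho carbon C5' (13) and a [1,5]-H shift with oxa-6π electrocyclisation closes ring D; excess phloroglucinol suppresses double annulation and shuttles protons, the sieves remove the water that would otherwise hydrate the ketene, and no stereocentre is formed.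

**Compound list**
1 | 3,4-dihydroxybenzaldehyde | O=Cc1ccc(O)c(O)c1 | starting material
2 | 3-chloro-3-methylbut-1-yne | CC(C)(Cl)C#C | starting material
3 | 3-hydroxy-4-[(2-methylbut-3-yn-2-yl)oxy]benzaldehyde | O=Cc1ccc(OC(C)(C)C#C)c(O)c1 | intermediate
4 | tert-butyl 2-methylbut-3-en-2-yl carbonate | CC(C)(C)OC(=O)OC(C)(C)C=C | starting material
5 | 3-[(2-methylbut-3-en-2-yl)oxy]-4-[(2-methylbut-3-yn-2-yl)oxy]benzaldehyde | O=Cc1ccc(OC(C)(C)C#C)c(OC(C)(C)C=C)c1 | intermediate
6 | tert-butyl diazoacetate | [N-]=[N+]=CC(=O)OC(C)(C)C | starting material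
7 | tert-butyl (2Z)-3-hydroxy-2-{3-[(2-methylbut-3-en-2-yl)oxy]-4-[(2-methylbut-3-yn-2-yl)oxy]phenyl}prop-2-enoate (enol form of the α-formyl arylacetate) | CC(C)(C)OC(=O)/C(=C\O)c1ccc(OC(C)(C)C#C)c(OC(C)(C)C=C)c1 | intermediate
8 | phloroglucinol (benzene-1,3,5-triol) | Oc1cc(O)cc(O)c1 | starting material
9 | tert-butyl (2Z)-3-hydroxy-2-{3-hydroxy-2-(3-methylbut-2-en-1-yl)-4-[(2-methylbut-3-yn-2-yl)oxy]phenyl}prop-2-enoate | CC(C)(C)OC(=O)/C(=C\O)c1ccc(OC(C)(C)C#C)c(O)c1CC=C(C)C | intermediate
10 | 2-{3-hydroxy-2-(3-methylbut-2-en-1-yl)-4-[(2-methylbut-3-yn-2-yl)oxy]phenyl}-3-oxoprop-2-enal (aryl(formyl)ketene) | O=C=C(C=O)c1ccc(OC(C)(C)C#C)c(O)c1CC=C(C)C | intermediate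
11 | (2Z)-3-hydroxy-2-{3-hydroxy-2-(3-methylbut-2-en-1-yl)-4-[(2-methylbut-3-yn-2-yl)oxy]phenyl}-1-(2,4,6-trihydroxyphenyl)prop-2-en-1-one | O/C=C(\C(=O)c1c(O)cc(O)cc1O)c1ccc(OC(C)(C)C#C)c(O)c1CC=C(C)C | intermediate
12 | 5,7-dihydroxy-3-{3-hydroxy-2-(3-methylbut-2-en-1-yl)-4-[(2-methylbut-3-yn-2-yl)oxy]phenyl}-4H-chromen-4-one | O=c1c(-c2ccc(OC(C)(C)C#C)c(O)c2CC=C(C)C)coc2cc(O)cc(O)c12 | intermediate
13 | 3-[3,4-dihydroxy-5-(3-methylbuta-1,2-dien-1-yl)-2-(3-methylbut-2-en-1-yl)phenyl]-5,7-dihydroxy-4H-chromen-4-one | O=c1c(-c2cc(C=C=C(C)C)c(O)c(O)c2CC=C(C)C)coc2cc(O)cc(O)c12 | intermediate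
14 | 5,7-dihydroxy-3-[8-hydroxy-2,2-dimethyl-7-(3-methylbut-2-en-1-yl)-2H-chromen-6-yl]-4H-chromen-4-one (achiral) | CC(C)=CCc1c(-c2coc3cc(O)cc(O)c3c2=O)cc2c(c1O)OC(C)(C)C=C2 | target

**Total step count:** 4. **Longest linear sequence:** 4 steps (1 → 3 → 5 → 7 → 14).

**Three steps most likely to fail**

Risk 1, step 4. The ketene may O-acylate phloroglucinol and close to a 3-arylcoumarin instead of C-acylating, or the two sigmatropic shifts may interfere with each other (ipso attack, intramolecular cycloaddition of the dienone) at 120–155 °C. The fallback sets out from 5, uses 8 as the A-ring source and comes back at 14; it makes the C4–C4a bond by organolithium acylation and closes ring C through an enaminone. Chloroform and DBU add to 5 to give the trichloromethyl carbinol F1. NaBH4/NaOH in aqueous tert-butanol (reductive Jocic homologation) turns it into the arylacetic acid F2, and CDI followed by MeNHOMe·HCl gives the Weinreb amide F3. Phloroglucinol 8 is converted (MOMCl, NaH, DMF) into 1,3,5-tris(methoxymethoxy)benzene F4. This is lithiated between two MOM-oxy groups (n-BuLi, THF, 0 °C; 2.2 equiv of the aryllithium, one being consumed by the alkyne C–H) and added to F3 at −78 °C to give the deoxybenzoin F5. DMF-DMA (toluene, 90 °C) gives the enaminone F6. After evaporation of the reagent, heating in o-xylene at 145 °C brings about both sigmatropic rearrangements and gives the rearranged enaminone F7 (ring D closed, 2'-prenyl and 3'-OH in place). Finally 3 M HCl in MeOH at 40 °C removes the three MOM groups and closes ring C by conjugate addition–elimination, which gives 14.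

Risk 2, step 3. The tertiary allyl aryl ether may ionise under the acid catalyst, or hydride shift may compete and give the β-keto ester. The fallback sets out from 5 and comes back at 7. Darzens condensation of 5 with tert-butyl chloroacetate (t-BuOK, THF, −78 → 0 °C; base only) gives the glycidic ester F8 as a mixture of racemic cis and trans isomers. A catalytic mild Lewis acid (MgBr2·OEt2, CH2Cl2, −20 °C) opens the epoxide at the 4-alkoxybenzylic carbon and the tert-butoxycarbonyl group migrates (semipinacol-type 1,2-acyl shift), which gives 7 from either diastereomer.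

Risk 3, step 2. The 3-OH next to the bulky tertiary propargyl ether may react slowly, or palladium may equilibrate the product to the linear prenyl ether. The fallback sets out from 3 and comes back at 14; it builds the prenyl group from an allyl group. Allyl bromide and K2CO3 in DMF convert 3 into the allyl ether F9. The conditions of step 3 give the hydroxyacrylate F10, with no acid-labile allyl ether present. The conditions of step 4 in triglyme (155 °C, then 195 °C) give the 7-allyl chromene isoflavone F11, ring D closing before the allyl ether rearranges to C2'. Cross-metathesis with 2-methylbut-2-ene (Grubbs second-generation catalyst, CH2Cl2, 40 °C) converts the allyl into the prenyl group and gives 14.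

**Further compounds**
F1 | step 4 | 2,2,2-trichloro-1-{3-[(2-methylbut-3-en-2-yl)oxy]-4-[(2-methylbut-3-yn-2-yl)oxy]phenyl}ethan-1-ol (racemic) | OC(c1ccc(OC(C)(C)C#C)c(OC(C)(C)C=C)c1)C(Cl)(Cl)Cl
F2 | step 4 | {3-[(2-methylbut-3-en-2-yl)oxy]-4-[(2-methylbut-3-yn-2-yl)oxy]phenyl}acetic acid | OC(=O)Cc1ccc(OC(C)(C)C#C)c(OC(C)(C)C=C)c1
F3 | step 4 | N-methoxy-N-methyl-2-{3-[(2-methylbut-3-en-2-yl)oxy]-4-[(2-methylbut-3-yn-2-yl)oxy]phenyl}acetamide | CON(C)C(=O)Cc1ccc(OC(C)(C)C#C)c(OC(C)(C)C=C)c1
F4 | step 4 | 1,3,5-tris(methoxymethoxy)benzene | COCOc1cc(OCOC)cc(OCOC)c1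
F5 | step 4 | 2-{3-[(2-methylbut-3-en-2-yl)oxy]-4-[(2-methylbut-3-yn-2-yl)oxy]phenyl}-1-[2,4,6-tris(methoxymethoxy)phenyl]ethan-1-one | COCOc1cc(OCOC)c(C(=O)Cc2ccc(OC(C)(C)C#C)c(OC(C)(C)C=C)c2)c(OCOC)c1
F6 | step 4 | (2E)-3-(dimethylamino)-2-{3-[(2-methylbut-3-en-2-yl)oxy]-4-[(2-methylbut-3-yn-2-yl)oxy]phenyl}-1-[2,4,6-tris(methoxymethoxy)phenyl]prop-2-en-1-one | CN(C)/C=C(/C(=O)c1c(OCOC)cc(OCOC)cc1OCOC)c1ccc(OC(C)(C)C#C)c(OC(C)(C)C=C)c1
F7 | step 4 | (2E)-3-(dimethylamino)-2-[8-hydroxy-2,2-dimethyl-7-(3-methylbut-2-en-1-yl)-2H-chromen-6-yl]-1-[2,4,6-tris(methoxymethoxy)phenyl]prop-2-en-1-one | CN(C)/C=C(/C(=O)c1c(OCOC)cc(OCOC)cc1OCOC)c1cc2C=CC(C)(C)Oc2c(O)c1CC=C(C)C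
F8 | step 3 | tert-butyl 3-{3-[(2-methylbut-3-en-2-yl)oxy]-4-[(2-methylbut-3-yn-2-yl)oxy]phenyl}oxirane-2-carboxylate (racemic cis/trans mixture) | CC(C)(C)OC(=O)C1OC1c1ccc(OC(C)(C)C#C)c(OC(C)(C)C=C)c1
F9 | step 2 | 4-[(2-methylbut-3-yn-2-yl)oxy]-3-(prop-2-en-1-yloxy)benzaldehyde | O=Cc1ccc(OC(C)(C)C#C)c(OCC=C)c1
F10 | step 2 | tert-butyl (2Z)-3-hydroxy-2-{4-[(2-methylbut-3-yn-2-yl)oxy]-3-(prop-2-en-1-yloxy)phenyl}prop-2-enoate | CC(C)(C)OC(=O)/C(=C\O)c1ccc(OC(C)(C)C#C)c(OCC=C)c1
F11 | step 2 | 5,7-dihydroxy-3-[8-hydroxy-2,2-dimethyl-7-(prop-2-en-1-yl)-2H-chromen-6-yl]-4H-chromen-4-one | O=c1c(-c2cc3C=CC(C)(C)Oc3c(O)c2CC=C)coc2cc(O)cc(O)c12
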